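Reckon this flask on the fraction of X left, not on the products: take the logarithm of that fraction and you can read a slope.

common to all: X 0.050 M; D 0.2 mol%

| run | G | remark | time |
|---|---|---|---|
| east | 0.050 M | the very flask that is asked about, followed so far |  |
| flask | 0.0500 M |  | 10 min |

- east (time / min: Q / %, X / %): 0.250: 1.1, 97.6; 0.833: 0.9, 95.5; 1.33: 1.3, 92.1; 2.00: 2.1, 90.0; 3.00: 2.0, 81.0; 4.00: 5.9, 74.2; 5.00: 8.8, 70.0

(each reading ± 1 percentage point)

- the average divides the monomer in chains by the number of chains begun, living and dead together
- the earlier runs do not show the number of chains; that part of a forecast is a guess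

- average number of monomer units in a chain (chains begun, living or dead) at 10 min
- part of the X that has reacted at 10 min

The east run is the asked flask followed up to 5.00 min, so you simply draw its curve on. From the charge to 2.00 min, [X] falls to 90.0%, a starting slope of 0.0527 min⁻¹. Then the curve bends: from 2.00 min to 5.00 min, [X] goes on to 70.0%, and the slope of ln[X] over that stretch, which I call the loss constant, an apparent pseudo-first-order constant, reads 0.0838 min⁻¹, steeper than at the start. Q has its knee in the same readings, 2.0% at 3.00 min and 8.8% at 5.00 min. The X readings show no level yet.

Hold the loss constant and [X] crosses half its charge at 9.02 min and stands at 46.0% at 10 min. So my c is 54.0%, and with the slope rising so far I take that as the low side.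

The forecast gives 52% and a dp of 135, of which it says: “this part is a guess and the range is wide”.

The flask gives c = 58.6% and dp = 372.

    G + X → E (k = 0.0135 L mol⁻¹ s⁻¹)
    X + J → Q + J, rate k2*[J]*[X] (k = 33.4 L mol⁻¹ s⁻¹)
    X → L (k = 2.40 × 10⁻⁴ s⁻¹)
    X + D → J + Q (k = 0.0187 L mol⁻¹ s⁻¹)

At 10 min the flask holds 41.4% of its X against my 46.0%, and from 5.00 min on its loss constant is 0.101 min⁻¹, above the 0.0838 min⁻¹ I held. Now take the neighbouring flask, the same charge but with 0.12 M of G. Held at 0.0838 min⁻¹ from the charge, 10 min leaves 43.3% of the X, but the neighbouring flask has 26.3% left, a loss constant of 0.134 min⁻¹ averaged over the whole time. Its c is 73.7%, and E holds 49.2% of the X charged.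

Readings and results were generated by integration with constants of no real substance, noise included.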